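(The data stem from a simulated flask for substances that don't exist; noise was put on by code.)

Compare two clocks on a flask: the time it needs to use up its reagent at its early rate, and the time we allow it.

| flask | substrate | reagent | free catalyst | added ligand | remark | time |
|---|---|---|---|---|---|---|
| zeta | 0.82 M | 0.50 equiv | 0.89 mol% | 5 mM | run made earlier |  |
| beta | 0.82 M | 1 equiv | 0.59 mol% | 5 mM | run made earlier |  |
| birch | 0.82 M | 0.500 equiv | 0.59 mol% | 5.0 mM |  | 2.0 h |
| ash | 0.82 M | 0.500 equiv | 0.59 mol% | 10 mM |  | 2.0 h |
| alder | 0.82 M | 0.500 equiv | 0.59 mol% | 20 mM |  | 2.0 h |

- zeta (time / min: product / %, substrate / %): 3.00: 3.0, 96.3; 8.00: 7.9, 90.6; 15.0: 15.9, 85.3; 25.0: 23.7, 75.4; 30.0: 27.5, 72.5; 40.0: 33.0, 66.2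
- beta (time / min: product / %, substrate / %): 8.00: 6.5, 92.9; 15.0: 13.7, 85.8; 20.0: 17.6, 82.5; 30.0: 25.7, 73.6; 40.0: 33.1, 66.1

(standard deviation of a reading: 0.5 percentage points)

- "hardly changes" means that all values lie within two and a half points (for a concentration: within two and a half percent of the largest)
- no earlier run changes the charge of added ligand; that part of a forecast is a guess

* amount of product at the end, in percent of the substrate charged for birch, ash, alder, in this order
* how the row runs (hardly changes / rises, then falls / rises all the way / falls, then rises / falls all the way)

**Fastest rung.** In the zeta run, product and substrate still sum to 99.2% at 40.0 min, so within the scatter substrate becomes product one for one, and we see no material held up on the way. We assume that the reagent is also used one for one. At 0.500 equiv it is then the limiting reagent, and product in birch, ash and alder stops at half of the substrate charged.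

**Early rung.** The zeta run has the same reagent charge and added ligand as birch, and it gives 15.9% product in 15.0 min. We scale that rate by the catalyst loadings, 0.59 mol% over 0.89 mol%, assuming proportion, and divide the cap by it. This gives 71.2 min for birch: the fill time, the time to reach the cap if the early rate held.

**Allowed time.** Birch's fill time is shorter than its 2.0 h, so the reagent should nearly run down within the run and the rate should sag with it. If product approaches the cap exponentially with the fill time as its constant, birch ends near 40.7%. No run varies the ligand, so we guess that the fill time stretches in proportion to it. Ash then has 142 min, already longer than the time allowed, and alder has 285 min. These give 28.5% and 17.2%, so by our reckoning control passes from the cap to the clock between birch and ash.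

**The forecast.** The forecast, a little apart from our figures, reads 42%, 33% and 24%, so that the row falls all the way, on the ground that “Added ligand probably competes for the catalyst”.

**The result.** The flasks give 45.2%, 35.6% and 23.4%, and the row falls all the way.

    reagent + free catalyst → catalyst intermediate A (k = 0.260 L mol⁻¹ s⁻¹)
    catalyst intermediate A → catalyst intermediate B (k = 0.860 s⁻¹)
    substrate + catalyst intermediate B → catalyst intermediate C (k = 0.120 L mol⁻¹ s⁻¹)
    catalyst intermediate C → free catalyst + product (k = 0.110 s⁻¹)
    free catalyst + added ligand ⇌ idle complex, settled at all times (K = 720 L mol⁻¹)

**Alder's clock.** Read from the product at 1.00 h, birch's fill time is 95.6 min, longer than the early 71.2 min. It still lies under the 2.0 h allowed, and birch ends with 9.5% of its reagent left. Alder's, read the same way, is 226 min, beyond the time allowed, and alder ends with 53% of its reagent left and 83.1% of its catalyst as idle complex. The ligand's joining and the time allowed act together: removing that joining, or allowing tenfold time, lifts alder's product from 23.4% to 50.0%.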